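**Strategy.** The benzene ring is not brought in as such but grown from a squarate. Arene carbons C2', C3', C4' and C5', with para oxygens on C2' and C5' and a third oxygen on C4', are the four carbons of a cyclobutenone; C1' and C6' are the alkene carbons of a decalinyl-propenyl chain. Heating the 4-alkenyl-4-silyloxy-3-tert-butoxycyclobutenone opens the four-membered ring and forms the C1'–C2' bond, so the arene appears in one operation with O2' free, O4' as tert-butyl ether and O5' as silyl ether. The precursor is made from an exo Diels–Alder decalin aldehyde (ring B; C8, C9, C10) by homologation to an alkenyllithium, which adds to tert-butyl semisquarate.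

Key step: step 10

Remark on numbering: decalin carbons carry drimane-type numbers (C4 gem-dimethyl, C5=C6, C8 CH(CH3), C9 quaternary, C10 ring-fusion CH, C11 benzylic); arene carbons are primed (C1' on C11). "Dec" stands for the (1R,2R,8aS)-1,2,5,5-tetramethyl-1,2,3,5,6,7,8,8a-octahydronaphthalen-1-yl group (8R,9R,10S in drimane numbers). C8-methyl is cis to C11 and H10, and trans to C9-methyl.

Remark on stereochemistry: the target has the C8-methyl trans to the C9-methyl, which requires the Z (angelic) dienophile; the E (tiglic) isomer would give the C8 epimer.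

Assumption: the aryl sulfate is isolated as its ammonium salt and is written, like the target, as the free hydrogen sulfate.

Remark on convergence: 16 and 17 form as both epimers at the ring carbinol carbon and 11 may hold some Z isomer; all of these converge in step 10.

**Step 1**
Reactants: 1 2,2-dimethylcyclohexanone
Product: 3 6,6-dimethylcyclohex-1-en-1-yl trifluoromethanesulfonate, via lithium enolate 2 (not isolated)
Conditions: LiN(iPr)2, THF, −78 °C; PhNTf2, −78 °C → rt
Reagents that add atoms: N-phenylbis(trifluoromethanesulfonimide), O=S(=O)(N(c1ccccc1)S(=O)(=O)C(F)(F)F)C(F)(F)F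
Why: Deprotonation is possible only at C6 because C2 is quaternary, and O-sulfonylation of the lithium enolate (enolate triflation) should give a single enol triflate.

**Step 2**
Reactants: 3 6,6-dimethylcyclohex-1-en-1-yl trifluoromethanesulfonate
Product: 4 1-ethenyl-6,6-dimethylcyclohex-1-ene
Conditions: tributyl(vinyl)stannane, Pd(PPh3)4 (cat.), LiCl, THF, 65 °C
Reagents that add atoms: tributyl(vinyl)stannane, C=C[Sn](CCCC)(CCCC)CCCC
Why: Stille coupling of an enol triflate under zerovalent palladium catalysis with chloride assistance forms the diene under neutral conditions, so no double bond can shift.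

**Step 3**
Reactants: 5 angelic acid
Product: 6 (2Z)-2-methylbut-2-en-1-ol
Conditions: LiAlH4, Et2O, 0 °C
Reagents that add atoms: none
Why: Hydride reduction of the carboxylic acid proceeds by 1,2-delivery and should leave the Z-trisubstituted alkene and its geometry untouched.

**Step 4**
Reactants: 6 (2Z)-2-methylbut-2-en-1-ol
Product: 7 (2Z)-2-methylbut-2-enal
Conditions: Dess–Martin periodinane, NaHCO3, CH2Cl2, 0 °C; washed solution used directly
Reagents that add atoms: none
Why: The buffered Dess–Martin oxidation is fast and non-acidic, which should give the volatile Z-enal without isomerisation to the E-isomer.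

**Step 5**
Reactants: 4 1-ethenyl-6,6-dimethylcyclohex-1-ene; 7 (2Z)-2-methylbut-2-enal
Product: 8 (1R,2R,8aR)-1,2,5,5-tetramethyl-1,2,3,5,6,7,8,8a-octahydronaphthalene-1-carbaldehyde
Conditions: (R)-tetrahydro-1-(2-methylphenyl)-3,3-diphenyl-1H,3H-pyrrolo[1,2-c][1,3,2]oxazaborole (20 mol%), (CF3SO2)2NH (18 mol%), CH2Cl2, −78 → −40 °C
Reagents that add atoms: none
Why: Enantioselective Diels–Alder reaction catalysed by a cationic oxazaborolidine, in which C8 bonds to the CH2 terminus C7 and C9 to the ring terminus C10, suprafacial addition turns the Z geometry into the cis relation of C8-methyl and C9-formyl, the exo transition state (formyl kept away from C5 and its gem-dimethyl neighbour C4) puts H10 cis to the formyl group, and the (R)-catalyst should shield the Re face at C2 of the s-trans bound enal so that the diene adds to the Si face, which sets C8, C9 and C10 together.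

**Step 6**
Reactants: 8 decalin aldehyde
Product: 10 2-[(1R,2R,8aS)-1,2,5,5-tetramethyl-1,2,3,5,6,7,8,8a-octahydronaphthalen-1-yl]acetaldehyde (Dec-CH2-CHO), via enol ether 9 (not isolated)
Conditions: Ph3P(CH2OMe)Cl, KN(SiMe3)2, THF, 0 °C → rt; then 1 M aq HCl, THF, rt
Reagents that add atoms: (methoxymethyl)triphenylphosphonium chloride, COC[P+](c1ccccc1)(c1ccccc1)c1ccccc1.[Cl-]; water, O
Why: Wittig methoxymethylenation works on hindered α-quaternary aldehydes, and mild hydrolysis of the enol ether should give the one-carbon homologue, in which the former formyl carbon is C11, without touching C8, C9, C10 or the C5=C6 alkene.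

**Step 7**
Reactants: 10 Dec-CH2-CHO
Product: 11 (1R,2R,8aS)-1-[(2E)-3-iodoprop-2-en-1-yl]-1,2,5,5-tetramethyl-1,2,3,5,6,7,8,8a-octahydronaphthalene
Conditions: CHI3, CrCl2, THF–1,4-dioxane, 0 °C → rt
Reagents that add atoms: iodoform, IC(I)I
Why: Takai olefination with the geminal dichromium species formed from iodoform and divalent chromium converts an unhindered CH2–CHO aldehyde directly into the E-alkenyl iodide, whose two sp2 carbons become C1' and C6'.

**Step 8**
Reactants: 12 di-tert-butyl squarate
Product: 14 3-tert-butoxycyclobut-3-ene-1,2-dione, via carbinol 13 (not isolated)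
Conditions: LiAlH(OtBu)3, THF, −78 °C; aq NH4Cl; crude carbinol: (CF3CO)2O, Et2O, −78 → 0 °C
Reagents that add atoms: none
Why: Mono-reduction of one of the two equivalent carbonyls by the bulky hydride, then O-trifluoroacetylation, ionisation assisted by the enol ether oxygen and loss of the tert-butyl cation from the oxocarbenium ion, should give the semisquarate, as in the known conversion of squarate adducts into 3-alkoxycyclobutenediones.

**Step 9**
Reactants: 11 alkenyl iodide; 14 3-tert-butoxycyclobut-3-ene-1,2-dione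
Product: 17 3-tert-butoxy-4-[(tert-butyldimethylsilyl)oxy]-4-[(1E)-3-Dec-prop-1-en-1-yl]cyclobut-2-en-1-one, via alkenyllithium 15 (not isolated), via lithium alkoxide 16 (not isolated)
Conditions: t-BuLi (2 equiv), Et2O, −78 °C; added to 14, THF, −78 °C; then tBuMe2SiOSO2CF3, −78 → −20 °C
Reagents that add atoms: tert-butyldimethylsilyl trifluoromethanesulfonate, CC(C)(C)[Si](C)(C)OS(=O)(=O)C(F)(F)F
Why: Iodine–lithium exchange keeps the alkene geometry, the alkenyllithium should add 1,2 to the ketone carbonyl next to the tert-butoxy-bearing carbon (the other carbonyl is a deactivated vinylogous ester), and trapping the alkoxide in the same flask avoids isolating the acid-sensitive carbinol; the new carbinol centre is uncontrolled and is erased in step 10.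

**Step 10**
Reactants: 17 4-alkenyl-4-silyloxycyclobutenone
Product: 20 5-tert-butoxy-4-[(tert-butyldimethylsilyl)oxy]-2-(Dec-methyl)phenol, via dienylketene 18 (not isolated), via cyclohexadienone 19 (not isolated)
Conditions: toluene (degassed), 110 °C, base-washed glass
Reagents that add atoms: none
Why: Thermal conrotatory 4π ring opening breaks the bond between the carbonyl carbon and the silyloxy-bearing sp3 carbon and gives dienylketene 18; the silyloxy donor rotates outward, so the propenyl group turns inward and lies next to the ketene carbon. Disrotatory 6π electrocyclisation then joins the ketene carbon (C2') to the alkene terminus that carries C11 (C1') and closes the six-membered carbocycle as cyclohexadienone 19, whose enolisation gives the phenol. The closest known reaction type is the Moore ring expansion of 4-alkenyl-4-hydroxy- or 4-silyloxycyclobutenones from squarate esters to hydroquinone derivatives. No stereocentre is created, since the carbinol centre of 17 and the transient sp3 carbon of 19 both vanish, so both epimers of 17 and either alkene geometry converge. The selectivity that matters is the placing of the three oxygens, fixed beforehand by the site of alkenyllithium addition and during the step by outward rotation of the silyloxy group: the ketene oxygen becomes the free O2'–H, O5' stays silylated and O4' stays a tert-butyl ether. Neutral, unimolecular conditions should leave the C5=C6 alkene and C8, C9 and C10 untouched.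

**Step 11**
Reactants: 20 phenol
Product: 21 6-tert-butoxy-5-[(tert-butyldimethylsilyl)oxy]-2-hydroxy-3-(Dec-methyl)benzaldehyde
Conditions: MgCl2, Et3N, (CH2O)n, MeCN, 80 °C, argon
Reagents that add atoms: paraformaldehyde (as formaldehyde), C=O
Why: Magnesium-phenoxide-directed ortho-formylation (Casnati–Skattebøl) delivers formaldehyde only ortho to the free hydroxyl, and C3' is the single open ortho position because C1' is substituted.

**Step 12**
Reactants: 21 salicylaldehyde
Product: 22 3-tert-butoxy-4-[(tert-butyldimethylsilyl)oxy]-2-formyl-6-(Dec-methyl)phenyl 2,2,2-trichloroethyl sulfate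
Conditions: Cl3CCH2OSO2Cl, Et3N, DMAP (cat.), THF, 0 °C → rt
Reagents that add atoms: 2,2,2-trichloroethyl chlorosulfate, ClS(=O)(=O)OCC(Cl)(Cl)Cl
Why: O-Sulfonylation of the only free phenol with the chlorosulfate gives a neutral, acid-stable sulfate diester that can be chromatographed and carried through the deprotections.

**Step 13**
Reactants: 22 protected sulfate diester
Product: 24 2-formyl-3,4-dihydroxy-6-(Dec-methyl)phenyl 2,2,2-trichloroethyl sulfate, via mono-silyl ether 23 (not isolated)
Conditions: CF3CO2H–CH2Cl2 (1:9), 0 °C, short; evaporate; Et3N·3HF, MeCN, rt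
Reagents that add atoms: none
Why: Acidolysis of the aryl tert-butyl ether ortho to the formyl group should be much faster than protonation of the hindered C5=C6 alkene in dilute cold acid, and the weakly acidic fluoride source then cleaves the aryl silyl ether without attacking the sulfate diester.

**Step 14**
Reactants: 24 catechol sulfate diester
Product: 25 2-formyl-3,4-dihydroxy-6-(Dec-methyl)phenyl hydrogen sulfate (target)
Conditions: Zn dust, HCO2NH4, MeOH, rt, argon
Reagents that add atoms: none
Why: Zinc reduces the trichloroethyl group with β-elimination of 1,1-dichloroethene and releases the aryl sulfate monoester under near-neutral conditions that should spare the aldehyde, the catechol and the alkene.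

**Compound list**

1 | 2,2-dimethylcyclohexanone | CC1(C)CCCCC1=O | starting material
2 | lithium 6,6-dimethylcyclohex-1-en-1-olate | CC1(C)CCCC=C1O[Li] | intermediate
3 | 6,6-dimethylcyclohex-1-en-1-yl trifluoromethanesulfonate | CC1(C)CCCC=C1OS(=O)(=O)C(F)(F)F | intermediate
4 | 1-ethenyl-6,6-dimethylcyclohex-1-ene | C=CC1=CCCCC1(C)C | intermediate
5 | angelic acid, (2Z)-2-methylbut-2-enoic acid | C/C=C(/C)C(=O)O | starting material
6 | (2Z)-2-methylbut-2-en-1-ol | C/C=C(/C)CO | intermediate
7 | (2Z)-2-methylbut-2-enal | C/C=C(/C)C=O | intermediate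
8 | (1R,2R,8aR)-1,2,5,5-tetramethyl-1,2,3,5,6,7,8,8a-octahydronaphthalene-1-carbaldehyde | C[C@@H]1CC=C2[C@@H](CCCC2(C)C)[C@]1(C)C=O | intermediate
9 | (1R,2R,8aS)-1-(2-methoxyethenyl)-1,2,5,5-tetramethyl-1,2,3,5,6,7,8,8a-octahydronaphthalene (E/Z mixture) | C[C@@H]1CC=C2[C@@H](CCCC2(C)C)[C@]1(C)C=COC | intermediate
10 | 2-[(1R,2R,8aS)-1,2,5,5-tetramethyl-1,2,3,5,6,7,8,8a-octahydronaphthalen-1-yl]acetaldehyde | C[C@@H]1CC=C2[C@@H](CCCC2(C)C)[C@]1(C)CC=O | intermediate
11 | (1R,2R,8aS)-1-[(2E)-3-iodoprop-2-en-1-yl]-1,2,5,5-tetramethyl-1,2,3,5,6,7,8,8a-octahydronaphthalene | C[C@@H]1CC=C2[C@@H](CCCC2(C)C)[C@]1(C)C/C=C/I | intermediate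
12 | di-tert-butyl squarate, 3,4-di-tert-butoxycyclobut-3-ene-1,2-dione | CC(C)(C)OC1=C(OC(C)(C)C)C(=O)C1=O | starting material
13 | 2,3-di-tert-butoxy-4-hydroxycyclobut-2-en-1-one | CC(C)(C)OC1=C(OC(C)(C)C)C(O)C1=O | intermediate
14 | 3-tert-butoxycyclobut-3-ene-1,2-dione | CC(C)(C)OC1=CC(=O)C1=O | intermediate
15 | [(1E)-3-Dec-prop-1-en-1-yl]lithium | C[C@@H]1CC=C2[C@@H](CCCC2(C)C)[C@]1(C)C/C=C/[Li] | intermediate
16 | lithium 2-tert-butoxy-4-oxo-1-[(1E)-3-Dec-prop-1-en-1-yl]cyclobut-2-en-1-olate (both epimers) | C[C@@H]1CC=C2[C@@H](CCCC2(C)C)[C@]1(C)C/C=C/C1(O[Li])C(OC(C)(C)C)=CC1=O | intermediate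
17 | 3-tert-butoxy-4-[(tert-butyldimethylsilyl)oxy]-4-[(1E)-3-Dec-prop-1-en-1-yl]cyclobut-2-en-1-one (both epimers) | C[C@@H]1CC=C2[C@@H](CCCC2(C)C)[C@]1(C)C/C=C/C1(O[Si](C)(C)C(C)(C)C)C(OC(C)(C)C)=CC1=O | intermediate
18 | 3-tert-butoxy-4-[(tert-butyldimethylsilyl)oxy]-7-Dec-hepta-1,3,5-trien-1-one (dienylketene, alkenyl group cis to the ketene carbon across C3=C4) | C[C@@H]1CC=C2[C@@H](CCCC2(C)C)[C@]1(C)C/C=C/C(O[Si](C)(C)C(C)(C)C)=C(OC(C)(C)C)\C=C=O | intermediate
19 | 3-tert-butoxy-4-[(tert-butyldimethylsilyl)oxy]-6-(Dec-methyl)cyclohexa-2,4-dien-1-one | C[C@@H]1CC=C2[C@@H](CCCC2(C)C)[C@]1(C)CC3C=C(O[Si](C)(C)C(C)(C)C)C(OC(C)(C)C)=CC3=O | intermediate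
20 | 5-tert-butoxy-4-[(tert-butyldimethylsilyl)oxy]-2-(Dec-methyl)phenol | C[C@@H]1CC=C2[C@@H](CCCC2(C)C)[C@]1(C)Cc1cc(O[Si](C)(C)C(C)(C)C)c(OC(C)(C)C)cc1O | intermediate
21 | 6-tert-butoxy-5-[(tert-butyldimethylsilyl)oxy]-2-hydroxy-3-(Dec-methyl)benzaldehyde | C[C@@H]1CC=C2[C@@H](CCCC2(C)C)[C@]1(C)Cc1cc(O[Si](C)(C)C(C)(C)C)c(OC(C)(C)C)c(C=O)c1O | intermediate
22 | 3-tert-butoxy-4-[(tert-butyldimethylsilyl)oxy]-2-formyl-6-(Dec-methyl)phenyl 2,2,2-trichloroethyl sulfate | C[C@@H]1CC=C2[C@@H](CCCC2(C)C)[C@]1(C)Cc1cc(O[Si](C)(C)C(C)(C)C)c(OC(C)(C)C)c(C=O)c1OS(=O)(=O)OCC(Cl)(Cl)Cl | intermediate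
23 | 4-[(tert-butyldimethylsilyl)oxy]-2-formyl-3-hydroxy-6-(Dec-methyl)phenyl 2,2,2-trichloroethyl sulfate | C[C@@H]1CC=C2[C@@H](CCCC2(C)C)[C@]1(C)Cc1cc(O[Si](C)(C)C(C)(C)C)c(O)c(C=O)c1OS(=O)(=O)OCC(Cl)(Cl)Cl | intermediate
24 | 2-formyl-3,4-dihydroxy-6-(Dec-methyl)phenyl 2,2,2-trichloroethyl sulfate | C[C@@H]1CC=C2[C@@H](CCCC2(C)C)[C@]1(C)Cc1cc(O)c(O)c(C=O)c1OS(=O)(=O)OCC(Cl)(Cl)Cl | intermediate
25 | 2-formyl-3,4-dihydroxy-6-{[(1R,2R,8aS)-1,2,5,5-tetramethyl-1,2,3,5,6,7,8,8a-octahydronaphthalen-1-yl]methyl}phenyl hydrogen sulfate | C[C@@H]1CC=C2[C@@H](CCCC2(C)C)[C@]1(C)Cc1cc(O)c(O)c(C=O)c1OS(=O)(=O)O | target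

**Step count and risks**

Total: 14 steps. Longest linear sequence: 11 steps (steps 1, 2, 5, 6, 7, 9, 10, 11, 12, 13, 14).

Most likely to fail:

Step 5. The acid catalyst may rotate the C2=C3 bond of the bound Z-enal before cycloaddition, which would deliver the C8 epimer, and facial discrimination may be weak because the Z-methyl sits beside the catalyst-bound formyl group. (If only the sense of induction were reversed, the antipodal catalyst would be used.) The fallback sets out from 4 and 7 and comes back at 8. The two are combined without any acid under 12 kbar at rt, which cannot isomerise the enal and should give the racemic exo aldehyde F1. NaBH4 in MeOH reduces it to the racemic alcohol F2. Esterification with (S)-naproxen (DCC, DMAP, CH2Cl2) gives the naproxen ester F3 of the wanted enantiomer and its diastereomer F4, which are separated by chromatography or crystallisation. LiAlH4 releases the enantiopure alcohol F5 from F3, and Dess–Martin oxidation returns 8.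

Step 11. The formaldehyde held on the magnesium phenoxide must attack a position wedged between the hydroxyl and the tert-butoxy group, so conversion may stall and the silyl ether may be lost on long heating. The fallback sets out from 20 and comes back at 21. Ortho-bromination with NBS and catalytic iPr2NH in CH2Cl2 at −78 °C, where C3' is the only position ortho or para to the free hydroxyl that is still open, gives the bromophenol F6. Deprotonation with MeLi, bromine–lithium exchange with t-BuLi in THF at −78 °C and quenching of the aryllithium with DMF gives 21 after aqueous work-up.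

Step 9. The strongly basic alkenyllithium may abstract the ring C–H of 14 in place of adding to the carbonyl, or the crowded tertiary alkoxide may be captured incompletely by the silyl triflate. The fallback sets out from 10 and 14 and comes back at 20. Dimethyl (1-diazo-2-oxopropyl)phosphonate with K2CO3 in MeOH converts 10 into the alkyne F7. Its less basic lithium acetylide (n-BuLi, THF, −78 °C) adds to 14, and trapping with tBuMe2SiOSO2CF3 gives the alkynyl silyl ether F8, whose linear substituent leaves the alkoxide more open. Semi-hydrogenation over Pd/CaCO3 poisoned with Pb(OAc)2 and quinoline gives the Z-alkenyl cyclobutenone F9, which undergoes the same ring opening and closure on heating in toluene and gives 20.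

**Further compounds**

F1 | step 5 | racemic (1R*,2R*,8aR*)-1,2,5,5-tetramethyl-1,2,3,5,6,7,8,8a-octahydronaphthalene-1-carbaldehyde | C[C@@H]1CC=C2[C@@H](CCCC2(C)C)[C@]1(C)C=O.C[C@H]1CC=C2[C@H](CCCC2(C)C)[C@@]1(C)C=O
F2 | step 5 | racemic [(1R*,2R*,8aR*)-1,2,5,5-tetramethyl-1,2,3,5,6,7,8,8a-octahydronaphthalen-1-yl]methanol | C[C@@H]1CC=C2[C@@H](CCCC2(C)C)[C@]1(C)CO.C[C@H]1CC=C2[C@H](CCCC2(C)C)[C@@]1(C)CO
F3 | step 5 | [(1R,2R,8aR)-1,2,5,5-tetramethyl-1,2,3,5,6,7,8,8a-octahydronaphthalen-1-yl]methyl (2S)-2-(6-methoxynaphthalen-2-yl)propanoate | C[C@@H]1CC=C2[C@@H](CCCC2(C)C)[C@]1(C)COC(=O)[C@@H](C)c1ccc2cc(OC)ccc2c1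
F4 | step 5 | [(1S,2S,8aS)-1,2,5,5-tetramethyl-1,2,3,5,6,7,8,8a-octahydronaphthalen-1-yl]methyl (2S)-2-(6-methoxynaphthalen-2-yl)propanoate | C[C@H]1CC=C2[C@H](CCCC2(C)C)[C@@]1(C)COC(=O)[C@@H](C)c1ccc2cc(OC)ccc2c1
F5 | step 5 | [(1R,2R,8aR)-1,2,5,5-tetramethyl-1,2,3,5,6,7,8,8a-octahydronaphthalen-1-yl]methanol | C[C@@H]1CC=C2[C@@H](CCCC2(C)C)[C@]1(C)CO
F6 | step 11 | 2-bromo-3-tert-butoxy-4-[(tert-butyldimethylsilyl)oxy]-6-(Dec-methyl)phenol | C[C@@H]1CC=C2[C@@H](CCCC2(C)C)[C@]1(C)Cc1cc(O[Si](C)(C)C(C)(C)C)c(OC(C)(C)C)c(Br)c1O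
F7 | step 9 | (1R,2R,8aS)-1,2,5,5-tetramethyl-1-(prop-2-yn-1-yl)-1,2,3,5,6,7,8,8a-octahydronaphthalene | C[C@@H]1CC=C2[C@@H](CCCC2(C)C)[C@]1(C)CC#C
F8 | step 9 | 3-tert-butoxy-4-[(tert-butyldimethylsilyl)oxy]-4-(3-Dec-prop-1-yn-1-yl)cyclobut-2-en-1-one | C[C@@H]1CC=C2[C@@H](CCCC2(C)C)[C@]1(C)CC#CC1(O[Si](C)(C)C(C)(C)C)C(OC(C)(C)C)=CC1=O
F9 | step 9 | 3-tert-butoxy-4-[(tert-butyldimethylsilyl)oxy]-4-[(1Z)-3-Dec-prop-1-en-1-yl]cyclobut-2-en-1-one | C[C@@H]1CC=C2[C@@H](CCCC2(C)C)[C@]1(C)C/C=C\C1(O[Si](C)(C)C(C)(C)C)C(OC(C)(C)C)=CC1=O
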